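**Retrosynthetic overview**
1. Aspergimarin B 23 ⇒ its 5,8-di-O-methyl ether tert-butyl ester 20. TFA frees the acid, and the para-hydroquinone is unmasked last by way of the quinone ((NH4)2Ce(NO3)6, then Na2S2O4).
2. 20 ⇒ isocoumarin 19. The R centre at C3 is set by catalyst-controlled hydrogenation of the C3=C4 enol-lactone bond.
3. 19 ⇒ 3,6-dimethoxybenzyne 17 + CO2 16 + terminal alkyne 7. One copper-catalysed operation makes C4–C4a, C8a–C1 and, as the ring-closing event, O2–C3. Lactone ring B is the only ring formed, on the preformed ring A.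
4. Enabling feature: in ring A the oxygens on C5 and C8 are para to each other and flank the C4a–C8a edge that carries C4 and C1. The aryne C4a≡C8a is therefore C2v-symmetric, and both directions of addition give the same product.
5. 7 ⇒ (S)-propylene oxide 2 (source of the side-chain S centre), a butynyl Grignard reagent and mono-tert-butyl succinate 6. 17 ⇒ 2,5-dimethoxyphenol 8 by directed ortho-silylation.

Key step: step 6

Numbering used: isochromenone numbering (C1 carbonyl, O2, C3, C4, C4a, C5 to C8, C8a). Ring A is the benzene ring and ring B is the lactone ring.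
Assumption: the ruthenium catalyst of step 7 is used as the antipode that adds hydrogen to the Si face of C3. Which ligand enantiomers these are is to be fixed on 8-methoxy-3-methylisocoumarin, whose reduction product has a known sign of rotation.

Step 1
Reactants: 1 (4-bromobut-1-yn-1-yl)trimethylsilane; 2 (S)-propylene oxide
Product: 5 (2S)-hept-6-yn-2-ol, via Grignard reagent 3 (not isolated), via silylated alkynol 4 (not isolated)
Conditions: Mg, THF, 40 °C; CuI (10 mol %), 2, THF, −30 → 0 °C; aqueous work-up; K2CO3 (cat.), MeOH, rt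
Reagents that add atoms: none
Why: Copper-catalysed SN2 opening of a terminal epoxide by a Grignard reagent occurs at the unsubstituted carbon, so the C–O stereocentre of 2 passes unchanged into 5 (S), and carbonate-catalysed methanolysis (protodesilylation) then frees the terminal alkyne.

Step 2
Reactants: 5 (2S)-hept-6-yn-2-ol; 6 4-tert-butoxy-4-oxobutanoic acid (mono-tert-butyl succinate)
Product: 7 tert-butyl (2S)-hept-6-yn-2-yl butanedioate
Conditions: DCC, DMAP (cat.), CH2Cl2, 0 °C → rt
Reagents that add atoms: none
Why: Steglich esterification acylates only the oxygen, so the S centre is retained, and the tert-butyl ester masks the acid that would otherwise quench the aryne and the organocopper species of step 6.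

Step 3
Reactants: 8 2,5-dimethoxyphenol
Product: 9 2,5-dimethoxyphenyl N-isopropylcarbamate
Conditions: i-PrNCO, Et3N (cat.), CH2Cl2, rt
Reagents that add atoms: isopropyl isocyanate CC(C)N=C=O
Why: Base-catalysed addition of the phenol to an isocyanate (carbamoylation) installs a strong ortho-directing group that mild base can remove later.

Step 4
Reactants: 9 2,5-dimethoxyphenyl N-isopropylcarbamate
Product: 13 3,6-dimethoxy-2-(trimethylsilyl)phenyl N-isopropylcarbamate, via N-silyl carbamate 10 (not isolated), via aryllithium 11 (not isolated), via bis-silyl carbamate 12 (not isolated)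
Conditions: TBSOTf, TMEDA, Et2O, 0 °C → rt; n-BuLi (2 equiv), TMEDA, −78 °C; TMSCl, −78 °C → rt; aq NaHSO4
Reagents that add atoms: trimethylsilyl chloride C[Si](C)(C)Cl
Why: In this directed ortho-metalation the transiently N-silylated carbamate has a single free ortho position, which is also ortho to a methoxy group, so lithiation and C-silylation should occur only there, and the N–Si bond is hydrolysed on work-up.

Step 5
Reactants: 13 3,6-dimethoxy-2-(trimethylsilyl)phenyl N-isopropylcarbamate
Product: 15 3,6-dimethoxy-2-(trimethylsilyl)phenyl trifluoromethanesulfonate, via silylphenol 14 (not isolated)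
Conditions: DBU, Et2NH, MeCN, 40 °C; then PhNTf2, rt
Reagents that add atoms: N-phenylbis(trifluoromethanesulfonimide) O=S(=O)(N(c1ccccc1)S(=O)(=O)C(F)(F)F)C(F)(F)F
Why: E1cB cleavage of the secondary carbamate (the isocyanate is scavenged by Et2NH) gives the phenoxide, which PhNTf2 triflates in the same flask to the ortho-silylaryl triflate aryne precursor.

Step 6
Reactants: 15 3,6-dimethoxy-2-(trimethylsilyl)phenyl trifluoromethanesulfonate; 7 tert-butyl (2S)-hept-6-yn-2-yl butanedioate; 16 carbon dioxide
Product: 19 tert-butyl (2S)-5-(5,8-dimethoxy-1-oxo-1H-isochromen-3-yl)pentan-2-yl butanedioate, via 3,6-dimethoxybenzyne 17 (not isolated), via cesium alkynylbenzoate 18 (not isolated)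
Conditions: CuCl(IPr) (10 mol %; IPr = 1,3-bis(2,6-diisopropylphenyl)imidazol-2-ylidene), CsF (3 equiv), Cs2CO3 (1.2 equiv), CO2 (1 atm), MeCN, 60 °C, 15 added slowly
Reagents that add atoms: none
Why: Fluoride removes the silyl group of 15 and triflate leaves to give aryne 17; the NHC-bound monovalent copper acetylide formed from 7 and Cs2CO3 carbocuprates the strained triple bond (C4–C4a), the ortho-alkynyl arylcopper inserts CO2 (C8a–C1), and carboxylate 18 adds through oxygen to the copper-activated alkyne carbon C3, after which protonation of the vinylcopper at C4 releases 19 and the catalyst. The closest known reaction type is the NHC–copper-catalysed three-component coupling of ortho-silylaryl triflate derived arynes, terminal alkynes and CO2 to 3-substituted isocoumarins. The only ring closed is lactone ring B, by a 6-endo-dig oxycupration that forms the O2–C3 bond. No stereocentre is created (C3 stays sp2 until step 7), and the S carbinol centre of 7 lies four carbons from the alkyne and takes no part. No regiocontrol is needed at the aryne, because each aryne carbon is ortho to one methoxy group and meta to the other, so the two are equivalent and either direction of addition gives the same 1,2,3,4-tetrasubstituted ring A. The selectivities that are needed are carboxylation of the arylcopper before its protonation (helped by the electron-rich ortho-methoxy arylcopper, CO2 saturation and slow aryne release) and 6-endo over 5-exo closure (helped by soft π-activation by copper and by the aromatic 2-pyranone character of the product).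

Step 7
Reactants: 19 tert-butyl (2S)-5-(5,8-dimethoxy-1-oxo-1H-isochromen-3-yl)pentan-2-yl butanedioate
Product: 20 tert-butyl (2S)-5-[(3R)-5,8-dimethoxy-1-oxo-3,4-dihydro-1H-isochromen-3-yl]pentan-2-yl butanedioate
Conditions: catalyst preformed from Ru(cod)(2-methylallyl)2, SINpEt·HBF4 (1,3-bis[1-(naphthalen-1-yl)ethyl]imidazolinium salt), KOtBu and 1,2-diphenylethane-1,2-diamine (3 mol % Ru); NaOtBu (10 mol %), H2 (50 bar), toluene, rt
Reagents that add atoms: none
Why: Asymmetric hydrogenation of the enol-lactone C3=C4 bond of 3-alkylisocoumarins with chiral ruthenium–NHC–diamine catalysts is a known reaction type, the ligand antipode that delivers hydrogen to the Si face of C3 sets the R configuration, and the remote S centre has no influence.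

Step 8
Reactants: 20 tert-butyl (2S)-5-[(3R)-5,8-dimethoxy-1-oxo-3,4-dihydro-1H-isochromen-3-yl]pentan-2-yl butanedioate
Product: 21 4-{[(2S)-5-[(3R)-5,8-dimethoxy-1-oxo-3,4-dihydro-1H-isochromen-3-yl]pentan-2-yl]oxy}-4-oxobutanoic acid
Conditions: TFA, CH2Cl2, 0 °C → rt
Reagents that add atoms: none
Why: Acidolysis of the tert-butyl ester (alkyl–oxygen cleavage with loss of isobutene) leaves the lactone, the secondary ester and the aryl methyl ethers untouched, and the C1 carbonyl still deactivates ring A enough for it to escape tert-butylation.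

Step 9
Reactants: 21 4-{[(2S)-5-[(3R)-5,8-dimethoxy-1-oxo-3,4-dihydro-1H-isochromen-3-yl]pentan-2-yl]oxy}-4-oxobutanoic acid
Product: 23 aspergimarin B, via quinone lactone 22 (not isolated)
Conditions: (NH4)2Ce(NO3)6 (2.5 equiv), MeCN–H2O, 0 °C, short contact; then aq Na2S2O4, EtOAc, rt
Reagents that add atoms: water O
Why: Oxidative demethylation of a 1,4-dimethoxybenzene by tetravalent cerium gives the para-quinone without touching the esters, the acid or either stereocentre, and dithionite reduction in the same work-up restores the hydroquinone oxidation level of the target.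

**Compound list**
1 | (4-bromobut-1-yn-1-yl)trimethylsilane | C[Si](C)(C)C#CCCBr | starting material
2 | (S)-propylene oxide | C[C@H]1CO1 | starting material
3 | [4-(trimethylsilyl)but-3-yn-1-yl]magnesium bromide | C[Si](C)(C)C#CCC[Mg]Br | intermediate
4 | (2S)-7-(trimethylsilyl)hept-6-yn-2-ol | C[C@@H](CCCC#C[Si](C)(C)C)O | intermediate
5 | (2S)-hept-6-yn-2-ol | C[C@@H](CCCC#C)O | intermediate
6 | 4-tert-butoxy-4-oxobutanoic acid | OC(=O)CCC(=O)OC(C)(C)C | starting material
7 | tert-butyl (2S)-hept-6-yn-2-yl butanedioate | C[C@@H](CCCC#C)OC(=O)CCC(=O)OC(C)(C)C | intermediate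
8 | 2,5-dimethoxyphenol | COc1ccc(OC)c(O)c1 | starting material
9 | 2,5-dimethoxyphenyl N-isopropylcarbamate | COc1ccc(OC)c(OC(=O)NC(C)C)c1 | intermediate
10 | 2,5-dimethoxyphenyl N-(tert-butyldimethylsilyl)-N-isopropylcarbamate | COc1ccc(OC)c(OC(=O)N(C(C)C)[Si](C)(C)C(C)(C)C)c1 | intermediate
11 | 2-lithio-3,6-dimethoxyphenyl N-(tert-butyldimethylsilyl)-N-isopropylcarbamate | COc1ccc(OC)c(OC(=O)N(C(C)C)[Si](C)(C)C(C)(C)C)c1[Li] | intermediate
12 | 3,6-dimethoxy-2-(trimethylsilyl)phenyl N-(tert-butyldimethylsilyl)-N-isopropylcarbamate | COc1ccc(OC)c(OC(=O)N(C(C)C)[Si](C)(C)C(C)(C)C)c1[Si](C)(C)C | intermediate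
13 | 3,6-dimethoxy-2-(trimethylsilyl)phenyl N-isopropylcarbamate | COc1ccc(OC)c(OC(=O)NC(C)C)c1[Si](C)(C)C | intermediate
14 | 3,6-dimethoxy-2-(trimethylsilyl)phenol | COc1ccc(OC)c(O)c1[Si](C)(C)C | intermediate
15 | 3,6-dimethoxy-2-(trimethylsilyl)phenyl trifluoromethanesulfonate | COc1ccc(OC)c(OS(=O)(=O)C(F)(F)F)c1[Si](C)(C)C | intermediate
16 | carbon dioxide | O=C=O | starting material
17 | 3,6-dimethoxybenzyne | COC1=CC=C(OC)C#C1 | intermediate
18 | cesium 2-[(6S)-6-(4-tert-butoxy-4-oxobutanoyloxy)hept-1-yn-1-yl]-3,6-dimethoxybenzoate | C[C@@H](CCCC#Cc1c(OC)ccc(OC)c1C(=O)[O-])OC(=O)CCC(=O)OC(C)(C)C.[Cs+] | intermediate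
19 | tert-butyl (2S)-5-(5,8-dimethoxy-1-oxo-1H-isochromen-3-yl)pentan-2-yl butanedioate | C[C@@H](CCCC1=Cc2c(OC)ccc(OC)c2C(=O)O1)OC(=O)CCC(=O)OC(C)(C)C | intermediate
20 | tert-butyl (2S)-5-[(3R)-5,8-dimethoxy-1-oxo-3,4-dihydro-1H-isochromen-3-yl]pentan-2-yl butanedioate | C[C@@H](CCC[C@@H]1Cc2c(OC)ccc(OC)c2C(=O)O1)OC(=O)CCC(=O)OC(C)(C)C | intermediate
21 | 4-{[(2S)-5-[(3R)-5,8-dimethoxy-1-oxo-3,4-dihydro-1H-isochromen-3-yl]pentan-2-yl]oxy}-4-oxobutanoic acid | C[C@@H](CCC[C@@H]1Cc2c(OC)ccc(OC)c2C(=O)O1)OC(=O)CCC(=O)O | intermediate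
22 | 4-{[(2S)-5-[(3R)-1,5,8-trioxo-3,4,5,8-tetrahydro-1H-isochromen-3-yl]pentan-2-yl]oxy}-4-oxobutanoic acid | C[C@@H](CCC[C@@H]1CC2=C(C(=O)C=CC2=O)C(=O)O1)OC(=O)CCC(=O)O | intermediate
23 | aspergimarin B, 4-{[(2S)-5-[(3R)-5,8-dihydroxy-1-oxo-3,4-dihydro-1H-isochromen-3-yl]pentan-2-yl]oxy}-4-oxobutanoic acid | C[C@@H](CCC[C@@H]1Cc2c(O)ccc(O)c2C(=O)O1)OC(=O)CCC(=O)O | target

**Step count**
Total step count: 9.
Longest linear sequence: 7 steps (steps 3 to 9, from 8).

**Steps most likely to fail**

Step 6. Protonation of the ortho-alkynyl arylcopper may outrun CO2 insertion. The carboxylate may be arylated by a second aryne. Ring closure may run in the 5-exo-dig mode under the basic conditions.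
The fallback installs the carboxyl carbon before the alkyne and closes the ring under π-acid catalysis. It sets out from 7 and comes back at 19.
- Commercial 2,5-dimethoxybenzoic acid F1 is lithiated between the carboxylate and the methoxy group (s-BuLi, TMEDA, THF, −78 °C) and quenched with I2 to give 2-iodo-3,6-dimethoxybenzoic acid F2.
- Esterification (MeI, K2CO3, DMF) gives methyl 2-iodo-3,6-dimethoxybenzoate F3.
- Sonogashira coupling with 7 (PdCl2(PPh3)2, CuI, Et3N, 60 °C) gives methyl 2-[(6S)-6-(4-tert-butoxy-4-oxobutanoyloxy)hept-1-yn-1-yl]-3,6-dimethoxybenzoate F4.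
- AuCl3 (cat.) in wet MeCN induces 6-endo-dig attack of the ester carbonyl oxygen on C3, with loss of the methyl group. This forms the same O2–C3 bond and gives 19.

Step 7. Facial selectivity may be poor, or hydrogen uptake slow, because the 5-methoxy group crowds C4. The alkoxide additive may start ester exchange.
The fallback gives up catalyst control in favour of separation. It sets out from 19 and comes back at 20. Hydrogenation over Pd/C (H2, EtOAc) should give 20 together with its C3 epimer, tert-butyl (2S)-5-[(3S)-5,8-dimethoxy-1-oxo-3,4-dihydro-1H-isochromen-3-yl]pentan-2-yl butanedioate F5. Because the side-chain centre is fixed, the two are diastereomers and are separated by preparative HPLC on a chiral stationary phase.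

Step 9. Electron transfer from the acyl-deactivated ring A may be slow. Water may add to the acylquinone. The quinone may tautomerise by loss of a C4 proton, which would endanger the C3 centre.
The fallback avoids the quinone altogether. It sets out from 21 and comes back at 23. Lewis-acid ether cleavage at the hydroquinone oxidation level (BBr3, CH2Cl2, −78 → 0 °C, then water) removes both methyl groups directly, and no new compound is made on the way.

**Further compounds**
F1 | step 6 | 2,5-dimethoxybenzoic acid | COc1ccc(OC)c(C(=O)O)c1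
F2 | step 6 | 2-iodo-3,6-dimethoxybenzoic acid | COc1ccc(OC)c(C(=O)O)c1I
F3 | step 6 | methyl 2-iodo-3,6-dimethoxybenzoate | COC(=O)c1c(OC)ccc(OC)c1I
F4 | step 6 | methyl 2-[(6S)-6-(4-tert-butoxy-4-oxobutanoyloxy)hept-1-yn-1-yl]-3,6-dimethoxybenzoate | C[C@@H](CCCC#Cc1c(OC)ccc(OC)c1C(=O)OC)OC(=O)CCC(=O)OC(C)(C)C
F5 | step 7 | tert-butyl (2S)-5-[(3S)-5,8-dimethoxy-1-oxo-3,4-dihydro-1H-isochromen-3-yl]pentan-2-yl butanedioate | C[C@@H](CCC[C@H]1Cc2c(OC)ccc(OC)c2C(=O)O1)OC(=O)CCC(=O)OC(C)(C)C
F0 | step 9 | none | none
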